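**Retrosynthetic overview**
- The target is the trans-(2R,3S) phenylcoumaran (8–5′ neolignan); ring A is the catechol-derived benzo ring and ring B the dihydrofuran ring. Disconnections run: ester hydrolysis, then the O1–C2 bond of ring B to an acyclic 1-aryl-2-(2-hydroxyaryl)propane-1,3-diol, then one oxidation level up at C2 to its racemic aryl ketone.
- Enabling feature: the para-methoxy group of the 3,4-dimethoxyphenyl ring on C2 makes the C2 cation an O-methylated para-quinone methide. The phenol oxygen on C7a is ortho to C3a, so only 5-exo closure onto C2 is possible (the C7 oxygen is meta to C3a). C3–H, flanked by the C2 carbonyl and ring A, is enolisable, which allows dynamic kinetic resolution.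
- The ketone comes from hydroxymethylation (C3–CH2OH) of a deoxybenzoin, made by palladium-catalysed α-arylation of 3′,4′-dimethoxyacetophenone with a bis-MOM 3-bromocaffeate (C3–C3a bond), itself from Wittig olefination and MOM protection of 3-bromo-4,5-dihydroxybenzaldehyde.
- Ring order: both benzene rings are bought; ring B is the only ring made. It is closed in step 5, in the same pot that sets C3 and C2 and removes both protecting groups.

Key step: step 5

Remark: both starting materials are taken as commercial.

Step 1
Reactants: 1 3-bromo-4,5-dihydroxybenzaldehyde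
Product: 2 3-bromo-4,5-bis(methoxymethoxy)benzaldehyde
Conditions: MOMCl (2.5 equiv), K2CO3 (4 equiv), acetone, 0 °C to rt
Reagents that add atoms: chloromethyl methyl ether, COCCl
Why: Williamson-type O-alkylation of both phenoxides should give two methoxymethyl acetals that tolerate base, zerovalent palladium and hydride transfer and are meant to fall off in the acid stage of step 5; no stereocenter is formed.

Step 2
Reactants: 2 3-bromo-4,5-bis(methoxymethoxy)benzaldehyde
Product: 3 methyl (E)-3-[3-bromo-4,5-bis(methoxymethoxy)phenyl]prop-2-enoate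
Conditions: Ph3P=CHCO2Me (1.2 equiv), toluene, 80 °C
Reagents that add atoms: methyl (triphenylphosphoranylidene)acetate, COC(=O)C=P(c1ccccc1)(c1ccccc1)c1ccccc1
Why: Wittig olefination with a stabilised ylide should give the E-enoate selectively and removes the free aldehyde before the enolate chemistry of step 3 and the hydride transfer of step 5.

Step 3
Reactants: 3 methyl (E)-3-[3-bromo-4,5-bis(methoxymethoxy)phenyl]prop-2-enoate; 4 1-(3,4-dimethoxyphenyl)ethanone
Product: 5 methyl (E)-3-[3-[2-(3,4-dimethoxyphenyl)-2-oxoethyl]-4,5-bis(methoxymethoxy)phenyl]prop-2-enoate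
Conditions: Pd2(dba)3 (2 mol%), Xantphos (4.5 mol%), K3PO4 (2.5 equiv), toluene, 80 °C
Reagents that add atoms: none
Why: Palladium-catalysed ketone α-arylation (oxidative addition of zerovalent palladium into the C–Br bond, transmetalation with the potassium enolate of 4, reductive elimination) should forge the future C3–C3a bond, with the mild phosphate base sparing the ester and enoate and the ortho-alkoxy group of the new aryl substituent discouraging a second arylation.

Step 4
Reactants: 5 methyl (E)-3-[3-[2-(3,4-dimethoxyphenyl)-2-oxoethyl]-4,5-bis(methoxymethoxy)phenyl]prop-2-enoate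
Product: 6 methyl (E)-3-[3-[1-(3,4-dimethoxyphenyl)-3-hydroxy-1-oxopropan-2-yl]-4,5-bis(methoxymethoxy)phenyl]prop-2-enoate (racemic)
Conditions: 37% aq. HCHO (1.2 equiv), K2CO3 (0.2 equiv), THF/MeOH, rt
Reagents that add atoms: formaldehyde, C=O
Why: Base-catalysed crossed aldol addition (hydroxymethylation) at the doubly activated benzylic methylene should install the CH2OH carbon, and the new stereocenter is left racemic on purpose because it stays enolisable and is set in step 5.

Step 5
Reactants: 6 methyl (E)-3-[3-[1-(3,4-dimethoxyphenyl)-3-hydroxy-1-oxopropan-2-yl]-4,5-bis(methoxymethoxy)phenyl]prop-2-enoate (racemic)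
Product: 9 methyl (E)-3-[(2R,3S)-2-(3,4-dimethoxyphenyl)-7-hydroxy-3-(hydroxymethyl)-2,3-dihydro-1-benzofuran-5-yl]prop-2-enoate, via (1R,2S)-diol 7 (not isolated), via benzylic cation 8 (not isolated)
Conditions: RuCl[(R,R)-TsDPEN](p-cymene) (2 mol%), HCO2H–Et3N (5:2 azeotrope), EtOAc, 40 °C; then MeOH, conc. HCl, 45 °C (one pot)
Reagents that add atoms: none
Why: Noyori-type asymmetric transfer hydrogenation with dynamic kinetic resolution: C3–H of 6 lies between the aryl ketone and ring A, so the two enantiomers of 6 interconvert by enolisation in the formic acid–amine buffer while the ruthenium hydride reduces, by outer-sphere hydride transfer, the enantiomer whose catalyst-preferred carbonyl face is anti to the large C3 aryl group, which should give diol 7. Hydrochloric acid in methanol then removes both methoxymethyl acetals and ionises the benzylic alcohol to cation 8, an O-methylated para-quinone methide stabilised by the para-methoxy group of the dimethoxyphenyl ring, and the phenol oxygen on C7a closes ring B by 5-exo-trig attack on C2, the same event that ends phenylcoumaran (8–5′) biosynthesis. The closest known reaction types are the one-pot transfer hydrogenation/acid cyclisation of 2′-hydroxyisoflavanones to pterocarpans and the acid-mediated closure of 1-aryl-2-(2-hydroxyaryl)propane-1,3-diols to trans-phenylcoumarans. C3 (S) is set by the catalyst through the dynamic kinetic resolution, whereas C2 (R) is set by C3 under substrate control, because closure of the planar cation places the aryl group anti to CH2OH and any cis isomer can re-ionise to the more stable trans one, so the carbinol configuration of 7 is irrelevant. The step needs reduction to outrun β-elimination of water from the enolisable β-hydroxy ketone (the mildly acidic buffer and the poor leaving group should secure this), ketone over enoate reduction (inherent to this catalyst class) and capture of the cation by the right oxygen, which the substrate secures because only the C7a oxygen reaches C2 in a strain-free ring, the C7 oxygen being meta to C3a and the primary alcohol able to form only an oxetane.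

Step 6
Reactants: 9 methyl (E)-3-[(2R,3S)-2-(3,4-dimethoxyphenyl)-7-hydroxy-3-(hydroxymethyl)-2,3-dihydro-1-benzofuran-5-yl]prop-2-enoate
Product: 10 (E)-3-[(2R,3S)-2-(3,4-dimethoxyphenyl)-7-hydroxy-3-(hydroxymethyl)-2,3-dihydro-1-benzofuran-5-yl]prop-2-enoic acid
Conditions: LiOH·H2O (5 equiv), THF/MeOH/H2O, rt, degassed; then 1 M HCl to pH 3
Reagents that add atoms: lithium hydroxide, [Li+].[OH-]
Why: Saponification of the methyl enoate should give the acid without touching either stereocenter, since C3–H is only benzylic and C2 is an ether carbon, and the E-alkene is retained.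

**Compound list**
1 | 3-bromo-4,5-dihydroxybenzaldehyde | O=Cc1cc(O)c(O)c(Br)c1 | starting material
2 | 3-bromo-4,5-bis(methoxymethoxy)benzaldehyde | O=Cc1cc(OCOC)c(OCOC)c(Br)c1 | intermediate
3 | methyl (E)-3-[3-bromo-4,5-bis(methoxymethoxy)phenyl]prop-2-enoate | COC(=O)/C=C/c1cc(OCOC)c(OCOC)c(Br)c1 | intermediate
4 | 1-(3,4-dimethoxyphenyl)ethanone | CC(=O)c1ccc(OC)c(OC)c1 | starting material
5 | methyl (E)-3-[3-[2-(3,4-dimethoxyphenyl)-2-oxoethyl]-4,5-bis(methoxymethoxy)phenyl]prop-2-enoate | COC(=O)/C=C/c1cc(OCOC)c(OCOC)c(CC(=O)c2ccc(OC)c(OC)c2)c1 | intermediate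
6 | methyl (E)-3-[3-[1-(3,4-dimethoxyphenyl)-3-hydroxy-1-oxopropan-2-yl]-4,5-bis(methoxymethoxy)phenyl]prop-2-enoate (racemic) | COC(=O)/C=C/c1cc(OCOC)c(OCOC)c(C(CO)C(=O)c2ccc(OC)c(OC)c2)c1 | intermediate
7 | methyl (E)-3-[3-[(1R,2S)-1-(3,4-dimethoxyphenyl)-1,3-dihydroxypropan-2-yl]-4,5-bis(methoxymethoxy)phenyl]prop-2-enoate | COC(=O)/C=C/c1cc(OCOC)c(OCOC)c([C@@H](CO)[C@@H](O)c2ccc(OC)c(OC)c2)c1 | intermediate
8 | (2S)-1-(3,4-dimethoxyphenyl)-2-[2,3-dihydroxy-5-[(E)-3-methoxy-3-oxoprop-1-enyl]phenyl]-3-hydroxypropan-1-ylium (benzylic cation) | COC(=O)/C=C/c1cc(O)c(O)c([C@@H](CO)[CH+]c2ccc(OC)c(OC)c2)c1 | intermediate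
9 | methyl (E)-3-[(2R,3S)-2-(3,4-dimethoxyphenyl)-7-hydroxy-3-(hydroxymethyl)-2,3-dihydro-1-benzofuran-5-yl]prop-2-enoate | COc1ccc([C@@H]2Oc3c(O)cc(/C=C/C(=O)OC)cc3[C@H]2CO)cc1OC | intermediate
10 | (E)-3-[(2R,3S)-2-(3,4-dimethoxyphenyl)-7-hydroxy-3-(hydroxymethyl)-2,3-dihydro-1-benzofuran-5-yl]prop-2-enoic acid | COc1ccc([C@@H]2Oc3c(O)cc(/C=C/C(=O)O)cc3[C@H]2CO)cc1OC | target

**Step count**
Total step count: 6. Longest linear sequence: 6 steps (1 to 10 through 2, 3, 5, 6 and 9); 4 enters at step 3.

**Steps most likely to fail**

Step 5. What may go wrong: too little kinetic discrimination between the two interconverting C3 epimers of 6 during hydride transfer, which after the stereoconvergent ionisation would show up as loss of enantiopurity; or β-elimination of water and retro-aldol loss of formaldehyde outrunning the reduction. The fallback replaces dynamic kinetic resolution by auxiliary control; it sets out from 3 and comes back at 7. Negishi coupling of 3 with the Reformatsky reagent of 2-(trimethylsilyl)ethyl bromoacetate (Pd(dba)2, Q-Phos, THF, rt) should give the 2-(trimethylsilyl)ethyl arylacetate F1. TBAF in THF should unmask the arylacetic acid F2. Its mixed pivalic anhydride (PivCl, Et3N) should acylate (R)-4-benzyl-1,3-oxazolidin-2-one (LiCl) to give the imide F3. An Evans syn-aldol addition (Bu2BOTf, iPr2NEt, CH2Cl2, −78 to 0 °C) to 3,4-dimethoxybenzaldehyde should give the syn-aldol adduct F4, in which the auxiliary fixes the future C3. LiBH4 (THF, H2O, 0 °C) should then cleave the auxiliary reductively, sparing the methyl enoate, to give 7 as an isolated compound, which is taken through the acid stage of step 5 to 9.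

Step 3. What may go wrong: conjugate addition of the ketone enolate to the enoate, a second arylation of the more acidic product, or slow oxidative addition at the ortho-alkoxy C–Br bond. The fallback reverses the polarity of the coupling; it sets out from 3 and comes back at 5. Miyaura borylation of 3 (B2pin2, PdCl2(dppf), KOAc, 1,4-dioxane, 85 °C) should give the aryl pinacol boronate F5. A Suzuki–Miyaura coupling of F5 with 2-bromo-1-(3,4-dimethoxyphenyl)ethanone (Pd(OAc)2, SPhos, K3PO4, THF/H2O, rt) should then give 5 without a ketone enolate being generated next to the enoate.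

Step 4. What may go wrong: a second formaldehyde addition at the remaining acidic C–H, or dehydration of the aldol to the α-aryl enone under base. The fallback brings in the one-carbon unit at the aldehyde oxidation level; it sets out from 5 and comes back at 6. Claisen formylation of 5 (HCO2Me, NaOMe, THF, 0 °C to rt) should give the α-formyl ketone F6 (mainly as its enol), which cannot take up a second one-carbon unit. F6 is put directly into step 5, where the ruthenium hydride should reduce the formyl group first and so generate 6 in the flask before the dynamic kinetic resolution.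

**Further compounds**
F1 | step 5 | 2-(trimethylsilyl)ethyl 2-[5-[(E)-3-methoxy-3-oxoprop-1-enyl]-2,3-bis(methoxymethoxy)phenyl]acetate | COC(=O)/C=C/c1cc(OCOC)c(OCOC)c(CC(=O)OCC[Si](C)(C)C)c1
F2 | step 5 | 2-[5-[(E)-3-methoxy-3-oxoprop-1-enyl]-2,3-bis(methoxymethoxy)phenyl]acetic acid | COC(=O)/C=C/c1cc(OCOC)c(OCOC)c(CC(=O)O)c1
F3 | step 5 | methyl (E)-3-[3-[2-[(4R)-4-benzyl-2-oxo-1,3-oxazolidin-3-yl]-2-oxoethyl]-4,5-bis(methoxymethoxy)phenyl]prop-2-enoate | COC(=O)/C=C/c1cc(OCOC)c(OCOC)c(CC(=O)N2[C@H](Cc3ccccc3)COC2=O)c1
F4 | step 5 | methyl (E)-3-[3-[(2R,3R)-1-[(4R)-4-benzyl-2-oxo-1,3-oxazolidin-3-yl]-3-(3,4-dimethoxyphenyl)-3-hydroxy-1-oxopropan-2-yl]-4,5-bis(methoxymethoxy)phenyl]prop-2-enoate | COC(=O)/C=C/c1cc(OCOC)c(OCOC)c([C@@H](C(=O)N2[C@H](Cc3ccccc3)COC2=O)[C@@H](O)c2ccc(OC)c(OC)c2)c1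
F5 | step 3 | methyl (E)-3-[3,4-bis(methoxymethoxy)-5-(4,4,5,5-tetramethyl-1,3,2-dioxaborolan-2-yl)phenyl]prop-2-enoate | COC(=O)/C=C/c1cc(OCOC)c(OCOC)c(B2OC(C)(C)C(C)(C)O2)c1
F6 | step 4 | methyl (E)-3-[3-[1-(3,4-dimethoxyphenyl)-1,3-dioxopropan-2-yl]-4,5-bis(methoxymethoxy)phenyl]prop-2-enoate | COC(=O)/C=C/c1cc(OCOC)c(OCOC)c(C(C=O)C(=O)c2ccc(OC)c(OC)c2)c1
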